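Ring C of the lower flavan unit is disconnected at O1–C2 and C3–C4 into a ring-A salicylaldehyde (phenol oxygen O1 on C8a, formyl carbon C4 on the neighbouring C4a) and a cinnamaldehyde that brings C2, C3 and ring B. The key step exploits this ortho O1/C4 pair and the benzylic, oxygen-bearing C2: a chiral prolinol silyl ether lets O1 add to the enal β-carbon (setting C2) and the enamine carbon C3 then closes ring C onto C4 in one operation. The surplus formyl group on C3 is removed by decarbonylation, and hydroboration installs the trans C3 hydroxyl. The upper unit is (+)-catechin, joined through C6'–C8 by Negishi coupling before the annulation.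

Key step: step 9

Assumption: the C6'–C8 biaryl axis carries no defined configuration in the structure; rotamers about it are taken to interconvert, and intermediates may appear as rotamer mixtures.
Numbering: flavan numbering is used for both units (O1, C2, C3, C4, C4a, C5 to C8, C8a, primed numbers for ring B); the lower unit is the one bonded through C8.

Step 1
Reactants: 1 (+)-catechin
Product: 3 penta-O-benzyl-(+)-catechin, via tetra-O-benzyl-(+)-catechin 2 (not isolated)
Conditions: BnBr, K2CO3, DMF, 0 °C to rt; then NaH, BnBr, 0 °C to rt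
Reagents that add atoms: benzyl bromide, BrCc1ccccc1
Why: Williamson etherification in two stages, the four phenols first under carbonate, so that NaH (needed for the C3 alcohol) meets no free phenoxide and cannot open ring C by quinone-methide formation; C2 and C3 keep the (2R,3S) configuration of (+)-catechin.

Step 2
Reactants: 3 penta-O-benzyl-(+)-catechin
Product: 4 6,8-dibromo-penta-O-benzyl-(+)-catechin
Conditions: NBS (2.05 equiv), CH2Cl2, −20 °C to rt, dark
Reagents that add atoms: N-bromosuccinimide, O=C1CCC(=O)N1Br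
Why: Electrophilic aromatic bromination should go to the two free positions C6 and C8 of the phloroglucinol-type ring A, the most nucleophilic sites of 3; the bromines block ring A for step 3 and leave in step 12.

Step 3
Reactants: 4 6,8-dibromo-penta-O-benzyl-(+)-catechin
Product: 5 6,8-dibromo-6'-iodo-penta-O-benzyl-(+)-catechin
Conditions: NIS (1.2 equiv), TFA (0.3 equiv), MeCN/CH2Cl2, 0 °C to rt, dark
Reagents that add atoms: N-iodosuccinimide, O=C1CCC(=O)N1I
Why: With ring A fully substituted, electrophilic aromatic iodination should occur on ring B at C6', which is para to the 3'-benzyloxy group and ortho to C1', whereas C2' is flanked on both sides.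

Step 4
Reactants: 6 3,5-bis(benzyloxy)phenol
Product: 7 1,3-bis(benzyloxy)-5-(methoxymethoxy)benzene
Conditions: MOMCl, iPr2NEt, CH2Cl2, 0 °C to rt
Reagents that add atoms: chloromethyl methyl ether, COCCl
Why: O-Alkylation gives the MOM ether, the strongest directing group of the three ethers for the ortho-lithiation of step 5 and removable later without touching benzyl ethers.

Step 5
Reactants: 7 1,3-bis(benzyloxy)-5-(methoxymethoxy)benzene; 5 6,8-dibromo-6'-iodo-penta-O-benzyl-(+)-catechin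
Product: 10 C6'–C8 biaryl MOM ether, via aryllithium 8 (not isolated), via arylzinc chloride 9 (not isolated)
Conditions: n-BuLi, THF, 0 °C; ZnCl2, 0 °C to rt; then 5, Pd2(dba)3 (2.5 mol%), SPhos (10 mol%), THF, 50 °C
Reagents that add atoms: none
Why: Directed ortho-metalation should occur at the carbon flanked by OMOM and OBn, and after transmetalation to zinc the Negishi coupling (zerovalent palladium with a bulky biarylphosphine) should insert only into the C–I bond, since each ring-A C–Br bond is shielded by two ortho oxygens.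

Step 6
Reactants: 10 C6'–C8 biaryl MOM ether
Product: 11 biaryl phenol
Conditions: 2 M HCl, MeOH/THF, 45 °C
Reagents that add atoms: none
Why: Acid-catalysed acetal exchange removes the MOM group and frees the phenol that becomes O1, benzyl ethers and the flavan ring being stable to dilute acid.

Step 7
Reactants: 11 biaryl phenol
Product: 12 biaryl salicylaldehyde
Conditions: MgCl2, Et3N, paraformaldehyde, THF, reflux
Reagents that add atoms: formaldehyde (from paraformaldehyde), C=O
Why: Magnesium-mediated ortho-formylation (magnesium phenoxide plus formaldehyde, then Oppenauer-type hydride transfer to a second formaldehyde) is specific for the position ortho to the free hydroxyl, and only C4a is free there, so the carbon that becomes C4 is placed next to O1.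

Step 8
Reactants: 13 3,4-bis(benzyloxy)benzaldehyde
Product: 14 (E)-3-[3,4-bis(benzyloxy)phenyl]prop-2-enal
Conditions: Ph3P=CHCHO, toluene, 80 °C
Reagents that add atoms: (triphenylphosphoranylidene)acetaldehyde, O=CC=P(c1ccccc1)(c1ccccc1)c1ccccc1
Why: Wittig olefination with the stabilised formylmethylene ylide should give the (E)-enal that carries C2, C3 and ring B of the lower unit.

Step 9
Reactants: 12 biaryl salicylaldehyde; 14 (E)-3-[3,4-bis(benzyloxy)phenyl]prop-2-enal (2–3 equiv)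
Product: 16 (2R)-2-aryl-2H-chromene-3-carbaldehyde of the lower unit, via oxa-Michael enamine 15 (not isolated)
Conditions: (S)-2-[diphenyl(trimethylsilyloxy)methyl]pyrrolidine (20 mol%), 2-nitrobenzoic acid (20 mol%), 4 Å MS, toluene, rt to 40 °C, dark
Reagents that add atoms: none
Why: The amine and 14 form an (E)-iminium ion, the only free phenol of 12 (O1–H) adds to its β-carbon (the future C2) to give enamine 15, and the nucleophilic enamine carbon C3 attacks the formyl carbon C4 held ortho to O1 on ring A, closing ring C by the C3–C4 bond; loss of one molecule of water and hydrolysis release the 3-formyl-2H-chromene and the catalyst. The closest known reaction type is the amine-catalysed domino oxa-Michael/aldol condensation of salicylaldehydes with cinnamaldehydes to 2-aryl-2H-chromene-3-carbaldehydes. Ring C closes in a 6-(enolexo)-exo-trig aldol step. The new stereocentre C2 is catalyst-controlled: the diphenyl(silyloxy)methyl group shields the Re face of the iminium β-carbon, so O1 should add to the Si face, which corresponds to 2R, while the carbinol formed at C4 is lost in the dehydration that makes the sequence irreversible. The step needs 1,4- instead of 1,2-addition (secured by iminium activation), a single oxygen nucleophile (all other hydroxyls are benzylated) and catalyst control over the remote catechin stereocentres and the biaryl axis, which lie far from C2.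

Step 10
Reactants: 16 (2R)-2-aryl-2H-chromene-3-carbaldehyde of the lower unit
Product: 17 (2S)-2-aryl-2H-chromene (flav-3-ene) of the lower unit
Conditions: RhCl(PPh3)3 (1.2 equiv), toluene, 90 °C, dark
Reagents that add atoms: none
Why: Tsuji–Wilkinson decarbonylation: the formyl C–H adds oxidatively to monovalent rhodium, CO migrates to the metal and C3–H reductive elimination leaves the C3=C4 alkene in place; no bond to C2 is touched, and heat and light are limited to suppress electrocyclic opening of the 2H-chromene.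

Step 11
Reactants: 17 (2S)-2-aryl-2H-chromene of the lower unit
Product: 19 nona-O-benzyl dibromo precursor of the target, via 3-boryl flavan 18 (not isolated)
Conditions: BH3·THF, THF, 0 °C to rt; then NaOH, H2O2, 0 °C to rt
Reagents that add atoms: hydrogen peroxide, OO
Why: Hydroboration–oxidation: borane should add syn with boron at C3 (the alkene carbon remote from the electron-rich ring A) on the face opposite to the C2 aryl group, and oxidation with retention then gives the 2,3-trans alcohol, i.e. (2R,3S).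

Step 12
Reactants: 19 nona-O-benzyl dibromo precursor
Product: 20 target biflavan-3-ol
Conditions: H2 (1 atm), Pd(OH)2/C, Et3N, THF/MeOH, rt
Reagents that add atoms: none
Why: Catalytic hydrogenolysis should cleave the nine benzyl ethers and reduce the two ring-A C–Br bonds (Et3N takes up HBr) without touching the stereocentres or the ring C–O bonds, as in standard debenzylation of catechin ethers.

Compound list
1 | (+)-catechin, (2R,3S)-2-(3,4-dihydroxyphenyl)chromane-3,5,7-triol | Oc1cc(O)c2c(c1)O[C@H](c1ccc(O)c(O)c1)[C@@H](O)C2 | starting material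
2 | (2R,3S)-5,7-bis(benzyloxy)-2-[3,4-bis(benzyloxy)phenyl]chroman-3-ol (tetra-O-benzyl-(+)-catechin) | c1ccccc1COc1cc(OCc2ccccc2)c2c(c1)O[C@H](c1ccc(OCc3ccccc3)c(OCc3ccccc3)c1)[C@@H](O)C2 | intermediate (not isolated)
3 | (2R,3S)-3,5,7-tris(benzyloxy)-2-[3,4-bis(benzyloxy)phenyl]chromane (penta-O-benzyl-(+)-catechin) | c1ccccc1COc1cc(OCc2ccccc2)c2c(c1)O[C@H](c1ccc(OCc3ccccc3)c(OCc3ccccc3)c1)[C@@H](OCc1ccccc1)C2 | intermediate
4 | (2R,3S)-3,5,7-tris(benzyloxy)-2-[3,4-bis(benzyloxy)phenyl]-6,8-dibromochromane | c1ccccc1COc1c(Br)c(OCc2ccccc2)c2c(c1Br)O[C@H](c1ccc(OCc3ccccc3)c(OCc3ccccc3)c1)[C@@H](OCc1ccccc1)C2 | intermediate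
5 | (2R,3S)-3,5,7-tris(benzyloxy)-2-[4,5-bis(benzyloxy)-2-iodophenyl]-6,8-dibromochromane | c1ccccc1COc1c(Br)c(OCc2ccccc2)c2c(c1Br)O[C@H](c1cc(OCc3ccccc3)c(OCc3ccccc3)cc1I)[C@@H](OCc1ccccc1)C2 | intermediate
6 | 3,5-bis(benzyloxy)phenol | Oc1cc(OCc2ccccc2)cc(OCc2ccccc2)c1 | starting material
7 | 1,3-bis(benzyloxy)-5-(methoxymethoxy)benzene | COCOc1cc(OCc2ccccc2)cc(OCc2ccccc2)c1 | intermediate
8 | [2,4-bis(benzyloxy)-6-(methoxymethoxy)phenyl]lithium | [Li]c1c(OCOC)cc(OCc2ccccc2)cc1OCc1ccccc1 | intermediate (not isolated)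
9 | [2,4-bis(benzyloxy)-6-(methoxymethoxy)phenyl]zinc chloride | Cl[Zn]c1c(OCOC)cc(OCc2ccccc2)cc1OCc1ccccc1 | intermediate (not isolated)
10 | (2R,3S)-3,5,7-tris(benzyloxy)-2-{4,5-bis(benzyloxy)-2-[2,4-bis(benzyloxy)-6-(methoxymethoxy)phenyl]phenyl}-6,8-dibromochromane | c1ccccc1COc1c(Br)c(OCc2ccccc2)c2c(c1Br)O[C@H](c1cc(OCc3ccccc3)c(OCc3ccccc3)cc1-c1c(OCOC)cc(OCc3ccccc3)cc1OCc1ccccc1)[C@@H](OCc1ccccc1)C2 | intermediate
11 | 3,5-bis(benzyloxy)-2-{4,5-bis(benzyloxy)-2-[(2R,3S)-3,5,7-tris(benzyloxy)-6,8-dibromochroman-2-yl]phenyl}phenol | c1ccccc1COc1c(Br)c(OCc2ccccc2)c2c(c1Br)O[C@H](c1cc(OCc3ccccc3)c(OCc3ccccc3)cc1-c1c(O)cc(OCc3ccccc3)cc1OCc1ccccc1)[C@@H](OCc1ccccc1)C2 | intermediate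
12 | 4,6-bis(benzyloxy)-3-{4,5-bis(benzyloxy)-2-[(2R,3S)-3,5,7-tris(benzyloxy)-6,8-dibromochroman-2-yl]phenyl}-2-hydroxybenzaldehyde | c1ccccc1COc1c(Br)c(OCc2ccccc2)c2c(c1Br)O[C@H](c1cc(OCc3ccccc3)c(OCc3ccccc3)cc1-c1c(O)c(C=O)c(OCc3ccccc3)cc1OCc1ccccc1)[C@@H](OCc1ccccc1)C2 | intermediate
13 | 3,4-bis(benzyloxy)benzaldehyde | O=Cc1ccc(OCc2ccccc2)c(OCc2ccccc2)c1 | starting material
14 | (E)-3-[3,4-bis(benzyloxy)phenyl]prop-2-enal | O=C/C=C/c1ccc(OCc2ccccc2)c(OCc2ccccc2)c1 | intermediate
15 | oxa-Michael enamine: 12 alkylated at the phenol oxygen by the benzylic carbon of an (E)-3-[3,4-bis(benzyloxy)phenyl]-1-{(S)-2-[diphenyl(trimethylsilyloxy)methyl]pyrrolidin-1-yl}prop-1-en-3-yl group, the O-bearing carbon configured as C2 of 16 | c1ccccc1COc1c(Br)c(OCc2ccccc2)c2c(c1Br)O[C@H](c1cc(OCc3ccccc3)c(OCc3ccccc3)cc1-c1c(OCc3ccccc3)cc(OCc3ccccc3)c(C=O)c1O[C@H](c1ccc(OCc3ccccc3)c(OCc3ccccc3)c1)/C=C/N1CCC[C@H]1C(c1ccccc1)(c1ccccc1)O[Si](C)(C)C)[C@@H](OCc1ccccc1)C2 | intermediate (not isolated)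
16 | (2R)-5,7-bis(benzyloxy)-2-[3,4-bis(benzyloxy)phenyl]-8-{4,5-bis(benzyloxy)-2-[(2R,3S)-3,5,7-tris(benzyloxy)-6,8-dibromochroman-2-yl]phenyl}-2H-chromene-3-carbaldehyde | c1ccccc1COc1c(Br)c(OCc2ccccc2)c2c(c1Br)O[C@H](c1cc(OCc3ccccc3)c(OCc3ccccc3)cc1-c1c(OCc3ccccc3)cc(OCc3ccccc3)c3c1O[C@H](c1ccc(OCc4ccccc4)c(OCc4ccccc4)c1)C(C=O)=C3)[C@@H](OCc1ccccc1)C2 | intermediate
17 | (2S)-5,7-bis(benzyloxy)-2-[3,4-bis(benzyloxy)phenyl]-8-{4,5-bis(benzyloxy)-2-[(2R,3S)-3,5,7-tris(benzyloxy)-6,8-dibromochroman-2-yl]phenyl}-2H-chromene (same spatial arrangement at C2 as 16; only the descriptor changes) | c1ccccc1COc1c(Br)c(OCc2ccccc2)c2c(c1Br)O[C@H](c1cc(OCc3ccccc3)c(OCc3ccccc3)cc1-c1c(OCc3ccccc3)cc(OCc3ccccc3)c3c1O[C@H](c1ccc(OCc4ccccc4)c(OCc4ccccc4)c1)C=C3)[C@@H](OCc1ccccc1)C2 | intermediate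
18 | 2,3-trans 3-boryl flavan: 17 with H added at C4 and BH2 at C3 anti to the C2 aryl group | c1ccccc1COc1c(Br)c(OCc2ccccc2)c2c(c1Br)O[C@H](c1cc(OCc3ccccc3)c(OCc3ccccc3)cc1-c1c(OCc3ccccc3)cc(OCc3ccccc3)c3c1O[C@H](c1ccc(OCc4ccccc4)c(OCc4ccccc4)c1)[C@@H](B)C3)[C@@H](OCc1ccccc1)C2 | intermediate (not isolated)
19 | (2R,3S)-5,7-bis(benzyloxy)-2-[3,4-bis(benzyloxy)phenyl]-8-{4,5-bis(benzyloxy)-2-[(2R,3S)-3,5,7-tris(benzyloxy)-6,8-dibromochroman-2-yl]phenyl}chroman-3-ol | c1ccccc1COc1c(Br)c(OCc2ccccc2)c2c(c1Br)O[C@H](c1cc(OCc3ccccc3)c(OCc3ccccc3)cc1-c1c(OCc3ccccc3)cc(OCc3ccccc3)c3c1O[C@H](c1ccc(OCc4ccccc4)c(OCc4ccccc4)c1)[C@@H](O)C3)[C@@H](OCc1ccccc1)C2 | intermediate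
20 | (2R,3S)-2-(3,4-dihydroxyphenyl)-8-{4,5-dihydroxy-2-[(2R,3S)-3,5,7-trihydroxychroman-2-yl]phenyl}chromane-3,5,7-triol | Oc1cc(O)c2c(c1)O[C@H](c1cc(O)c(O)cc1-c1c(O)cc(O)c3c1O[C@H](c1ccc(O)c(O)c1)[C@@H](O)C3)[C@@H](O)C2 | target

Total step count: 12. Longest linear sequence: 10 steps (steps 1, 2, 3, 5, 6, 7, 9, 10, 11, 12, from (+)-catechin).

Steps most likely to fail

Step 9. The oxa-Michael addition of the hindered, hydrogen-bonded phenol to an electron-rich enal may be too slow or reversible, and the facial selectivity at C2 may be eroded by retro-addition. The fallback sets out from 12 and returns at 17. Wittig methylenation of 12 (Ph3P=CH2, THF, 0 °C) gives the 2-vinylphenol F1. In parallel 14 is reduced (NaBH4, CeCl3, MeOH) to the cinnamyl alcohol F2 and acylated (ClCO2Me, pyridine) to the methyl carbonate F3. Iridium-catalysed asymmetric allylic etherification of the sodium salt of F1 with F3 ([Ir(cod)Cl]2, BINOL-derived phosphoramidite ligand bearing a bis(1-phenylethyl)amino group, the ligand enantiomer that leads to the (S)-configured branched ether, THF) gives the diene F4. Ring-closing metathesis (second-generation Grubbs catalyst, CH2Cl2, 40 °C) then closes ring C across C3=C4 with loss of ethene and arrives at 17 without passing through 16.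

Step 10. At the temperature of the decarbonylation the 2H-chromene may open and re-close electrocyclically, with loss of configuration at C2, or the alkene may migrate into conjugation with O1. The fallback sets out from 16 and returns at 19, with every operation at or below room temperature. Conjugate reduction of the enal (catalytic [CuH(PPh3)]6, PhSiH3, toluene, then aqueous NH4Cl) gives the saturated aldehyde F5 as C3 epimers, which is of no consequence. Chlorite oxidation (NaClO2, NaH2PO4, 2-methyl-2-butene) gives the acid F6. This is converted (2-mercaptopyridine N-oxide, DCC) into the thiohydroxamate ester F7, which is decarboxylated under visible light in the presence of TEMPO. The C3 radical should be trapped on the face opposite to the C2 aryl group to give the trans alkoxyamine F8, and N–O cleavage (Zn, AcOH) gives 19, so that steps 10 and 11 are replaced.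

Step 5. The tri-ortho-substituted C6'–C8 bond may form slowly, so that insertion into the ring-A C–Br bonds or protonation of the arylzinc competes. The lithiation of 7 may also occur between the two benzyloxy groups or at a benzylic CH2. The fallback, with reversed polarity, sets out from 5 and 6 and returns at 12. Miyaura borylation of 5 (B2pin2, PdCl2(dppf), KOAc, dioxane, 80 °C) gives the pinacol boronate F9. Phenol 6 is formylated ortho to the hydroxyl (MgCl2, Et3N, paraformaldehyde) to the salicylaldehyde F10, which is iodinated between the chelated hydroxyl and a benzyloxy group (NIS, CH2Cl2, 0 °C) to give the iodide F11. Suzuki–Miyaura coupling of F9 with F11 (Pd(OAc)2, SPhos, K3PO4, toluene/water, 60 °C) gives 12 directly, so that 7 to 11 are not needed.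

Further compounds
F1 | step 9 | 3,5-bis(benzyloxy)-2-{4,5-bis(benzyloxy)-2-[(2R,3S)-3,5,7-tris(benzyloxy)-6,8-dibromochroman-2-yl]phenyl}-6-vinylphenol | c1ccccc1COc1c(Br)c(OCc2ccccc2)c2c(c1Br)O[C@H](c1cc(OCc3ccccc3)c(OCc3ccccc3)cc1-c1c(O)c(C=C)c(OCc3ccccc3)cc1OCc1ccccc1)[C@@H](OCc1ccccc1)C2
F2 | step 9 | (E)-3-[3,4-bis(benzyloxy)phenyl]prop-2-en-1-ol | OC/C=C/c1ccc(OCc2ccccc2)c(OCc2ccccc2)c1
F3 | step 9 | (E)-3-[3,4-bis(benzyloxy)phenyl]allyl methyl carbonate | COC(=O)OC/C=C/c1ccc(OCc2ccccc2)c(OCc2ccccc2)c1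
F4 | step 9 | (S)-1-[3,4-bis(benzyloxy)phenyl]allyl ether of F1 (diene for ring closure) | c1ccccc1COc1c(Br)c(OCc2ccccc2)c2c(c1Br)O[C@H](c1cc(OCc3ccccc3)c(OCc3ccccc3)cc1-c1c(OCc3ccccc3)cc(OCc3ccccc3)c(C=C)c1O[C@H](c1ccc(OCc3ccccc3)c(OCc3ccccc3)c1)C=C)[C@@H](OCc1ccccc1)C2
F5 | step 10 | 3-formyl flavan of the lower unit (16 with C3=C4 reduced, C3 epimers) | c1ccccc1COc1c(Br)c(OCc2ccccc2)c2c(c1Br)O[C@H](c1cc(OCc3ccccc3)c(OCc3ccccc3)cc1-c1c(OCc3ccccc3)cc(OCc3ccccc3)c3c1O[C@H](c1ccc(OCc4ccccc4)c(OCc4ccccc4)c1)C(C=O)C3)[C@@H](OCc1ccccc1)C2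
F6 | step 10 | flavan-3-carboxylic acid of the lower unit (C3 epimers) | c1ccccc1COc1c(Br)c(OCc2ccccc2)c2c(c1Br)O[C@H](c1cc(OCc3ccccc3)c(OCc3ccccc3)cc1-c1c(OCc3ccccc3)cc(OCc3ccccc3)c3c1O[C@H](c1ccc(OCc4ccccc4)c(OCc4ccccc4)c1)C(C(O)=O)C3)[C@@H](OCc1ccccc1)C2
F7 | step 10 | 2-thioxopyridin-1(2H)-yl ester of F6 | c1ccccc1COc1c(Br)c(OCc2ccccc2)c2c(c1Br)O[C@H](c1cc(OCc3ccccc3)c(OCc3ccccc3)cc1-c1c(OCc3ccccc3)cc(OCc3ccccc3)c3c1O[C@H](c1ccc(OCc4ccccc4)c(OCc4ccccc4)c1)C(C(=O)ON1C=CC=CC1=S)C3)[C@@H](OCc1ccccc1)C2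
F8 | step 10 | 2,3-trans 3-(2,2,6,6-tetramethylpiperidin-1-yloxy) flavan of the lower unit (O-TEMPO ether of 19) | c1ccccc1COc1c(Br)c(OCc2ccccc2)c2c(c1Br)O[C@H](c1cc(OCc3ccccc3)c(OCc3ccccc3)cc1-c1c(OCc3ccccc3)cc(OCc3ccccc3)c3c1O[C@H](c1ccc(OCc4ccccc4)c(OCc4ccccc4)c1)[C@@H](ON1C(C)(C)CCCC1(C)C)C3)[C@@H](OCc1ccccc1)C2
F9 | step 5 | (2R,3S)-3,5,7-tris(benzyloxy)-2-[4,5-bis(benzyloxy)-2-(4,4,5,5-tetramethyl-1,3,2-dioxaborolan-2-yl)phenyl]-6,8-dibromochromane | c1ccccc1COc1c(Br)c(OCc2ccccc2)c2c(c1Br)O[C@H](c1cc(OCc3ccccc3)c(OCc3ccccc3)cc1B1OC(C)(C)C(C)(C)O1)[C@@H](OCc1ccccc1)C2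
F10 | step 5 | 2,4-bis(benzyloxy)-6-hydroxybenzaldehyde | O=Cc1c(O)cc(OCc2ccccc2)cc1OCc1ccccc1
F11 | step 5 | 4,6-bis(benzyloxy)-2-hydroxy-3-iodobenzaldehyde | O=Cc1c(O)c(I)c(OCc2ccccc2)cc1OCc1ccccc1
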